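The data stem from a simulated flask for substances that don't exist; the scatter is artificial.

Time was what I had to extend: Thursday's and Sunday's runs stopped at 40.0 min, while alpha and theta were to be read at 50 min. In scavenger, alpha lay nearest Thursday's run and theta nearest Sunday's.

| setting | Thursday's | Sunday's | alpha | theta |
|---|---|---|---|---|
| starting material | 0.057 M | 0.057 M | 0.057 M | 0.057 M |
| second substrate | 0.103 M | 0.103 M | 0.103 M | 0.103 M |
| scavenger | 0.071 M | 0.13 M | 0.0570 M | 0.110 M |
| free enzyme | 11 µM | 11 µM | 11 µM | 11 µM |
| remark | run made earlier | run made earlier |  |  |
| time |  |  | 50 min | 50 min |

| run | time / min | starting material / % | target / % |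
|---|---|---|---|
| Thursday's | 3.00 | 97.1 | 1.8 |
| Thursday's | 6.00 | 94.6 | 4.6 |
| Thursday's | 15.0 | 86.8 | 12.3 |
| Thursday's | 40.0 | 68.1 | 31.9 |
| Sunday's | 8.00 | 93.6 | 6.9 |
| Sunday's | 20.0 | 83.8 | 16.5 |
| Sunday's | 25.0 | 79.2 | 20.4 |
| Sunday's | 40.0 | 69.0 | 31.3 |

(scatter of a reading: 0.5 percentage points)



- part of the starting material that has reacted at the end, alpha
- part of the starting material that has reacted at the end, theta
- what raising the concentration of scavenger from its lowest to its highest value here does to the part of the starting material that has reacted (changes below 5 percentage points count as none) (it falls / no change / it rises)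

I read the two tables row against row. In the last row of Thursday's run, starting material and target summed to 100%, so I let target stand for the part reacted. From the start to 15.0 min, Thursday's target climbed by 0.00820 min⁻¹ as a fraction of the charge, and Sunday's climbed by 0.00825 min⁻¹ up to 20.0 min. From those rows to the last, the slopes were 0.00784 min⁻¹ and 0.00740 min⁻¹, so the line bent gently.

The last rows differed by 0.6 percentage points, close to the scatter of 0.5 points, although scavenger rose from 0.071 M to 0.13 M. I therefore merged the late slopes into one quantity, the creep s, the fraction of the charge turned into target per minute on the late stretch: 0.00762 min⁻¹.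

The remaining time was then a small correction to a measured value, 7.6 points. Added to each last reading, it gave me 39.5% for alpha and 38.9% for theta. Their gap of 0.6 points was smaller than 5 points.

The forecast gave 38.3% for alpha, 37.8% for theta and no change, reasoning that “Scavenger therefore seems to have little kinetic effect in this range”. Its figures stood below mine.

The flasks gave 39.0% for alpha and 38.9% for theta, a change of −0.12 points: no change.

    second complex → free enzyme + target (k = 1.90 s⁻¹)
    2 starting material → homo dimer (k = 8.70 × 10⁻⁶ M⁻¹ s⁻¹)
    first complex → loaded enzyme + first product (k = 11.0 s⁻¹)
    starting material + first product ⇌ idle adduct, settled at all times (K = 15.0 M⁻¹)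
    starting material + free enzyme ⇌ first complex (K = 39.0 M⁻¹, k = 5300 M⁻¹ s⁻¹)
    second substrate + loaded enzyme ⇌ second complex (K = 7.00 M⁻¹, k = 2600 M⁻¹ s⁻¹)
    scavenger + first product → scavenged by-product (k = 0.840 M⁻¹ s⁻¹)

Theta's target went from 20.0% at 25.0 min to 38.6% at 50.0 min, a creep of 0.00744 min⁻¹ beside my 0.00762 min⁻¹. Theta stood at this figure through the back reaction of second complex, which is one part of the reason, together with the reading at 50 min and not ten times later: without that back reaction it reached 81.3%, and at 500 min it stood at 100%. Alpha's answer moved by 5 points, the rest held, at free enzyme of 9.48 µM or 12.6 µM, so a run at such a charge is where the forecast could be shown wrong.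

For theta left until 180 min, the creep taken as a straight line from the start gave 137%, a figure above the charge and so no content of any flask, only my estimate that the time was long enough to use up most of the starting material. The flask held 99.7% target there, with starting material the limiting reagent at 0.011% against 45% of second substrate.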